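**Retrosynthetic overview**

1. The seven-membered lactone is opened at its C(=O)–O bond to ring A, and the diaryl ether is cut at the ring A carbon–oxygen bond; this gives chloro-pyranoquinone 10 and the ring B salicylate phenol 14.
2. Pyranoquinone 9 is cut at the ring A–C4 bond and at the O–C(CH3)2 bond of the pyran, back to 2,5-dihydroxy-3-prenyl-1,4-benzoquinone 6 and 3-methylbut-2-enal 7 (Knoevenagel condensation, then oxa-6π electrocyclization).
3. Feature: ring A is fully substituted, with four oxygens (phenol O, pyran O, lactone O, ether O) and two para carbon substituents (prenyl CH2 and pyran C4). This is the oxygen pattern of 2,5-dihydroxy-1,4-benzoquinone, whose single ring C–H lies between a carbonyl carbon and a hydroxyl carbon, exactly where pyran C4 and the pyran oxygen must sit.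
4. Quinone 6 is reached from 1,2,4,5-tetramethoxybenzene (lithiation/prenylation, oxidation, hydrolysis); ring B from 2,4,6-trihydroxybenzoic acid (allyl ester, C-prenylation, bis-protection).
5. Ring order: rings A and B are bought as six-membered carbocycles; the pyran ring is closed in step 4 and the seven-membered dioxepinone ring in step 12.

Key step: step 4

Remark: the target has no stereocentre, so no stereocontrol is needed; the ring B carboxyl is carried as an allyl ester because it can later be released at the allyl carbon, without attack on a carbonyl that has two ortho substituents.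

**Route**

Step 1
Reactants: 1 1,2,4,5-tetramethoxybenzene; 2 1-bromo-3-methylbut-2-ene
Product: 4 1,2,4,5-tetramethoxy-3-(3-methylbut-2-en-1-yl)benzene, via aryllithium 3 (not isolated)
Conditions: n-BuLi, TMEDA, THF, 0 °C; then 2, −78 °C → rt
Reagents that add atoms: none
Why: Directed ortho-lithiation at the ring C–H flanked by two methoxy groups, followed by SN2 alkylation of the aryllithium with the primary allylic bromide, should give the C-prenyl arene.

Step 2
Reactants: 4 1,2,4,5-tetramethoxy-3-(3-methylbut-2-en-1-yl)benzene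
Product: 5 2,5-dimethoxy-3-(3-methylbut-2-en-1-yl)-1,4-benzoquinone
Conditions: (NH4)2Ce(NO3)6, MeCN/H2O, 0 °C
Reagents that add atoms: water, O
Why: Oxidative demethylation of a 1,4-dimethoxyarene to the p-quinone should be fast enough at 0 °C to spare the trisubstituted alkene, and either para pair of methoxy groups leads to the same quinone.

Step 3
Reactants: 5 2,5-dimethoxy-3-(3-methylbut-2-en-1-yl)-1,4-benzoquinone
Product: 6 2,5-dihydroxy-3-(3-methylbut-2-en-1-yl)-1,4-benzoquinone
Conditions: 2 M NaOH, EtOH, 60 °C; then 1 M HCl, 0 °C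
Reagents that add atoms: sodium hydroxide, [Na+].[OH-]
Why: The two methoxyquinone carbons are vinylogous esters, so hydroxide should replace both methoxy groups by addition–elimination (vinylogous ester saponification), and cold dilute acid should release the dihydroxyquinone without cyclizing the prenyl group.

Step 4
Reactants: 6 2,5-dihydroxy-3-(3-methylbut-2-en-1-yl)-1,4-benzoquinone; 7 3-methylbut-2-enal
Product: 9 6-hydroxy-2,2-dimethyl-7-(3-methylbut-2-en-1-yl)-2H-chromene-5,8-dione, via Knoevenagel oxatriene 8 (not isolated)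
Conditions: ethylenediammonium diacetate (20 mol%), toluene, 80 °C
Reagents that add atoms: none
Why: The amine of the catalyst condenses with the enal to an iminium ion, the only ring C–H carbon of the hydroxyquinone (a vinylogous acid) adds to it, and loss of the amine gives the Knoevenagel 1-oxatriene 8. This intermediate should close by thermal oxa-6π electrocyclization, in which a carbonyl oxygen next to the alkylidene carbon bonds to the dimethyl-substituted terminus and forms the six-membered 2H-pyran ring. The closest known reaction is the formal [3+3] annulation of 2-hydroxy-1,4-naphthoquinone and of 2,5-dihydroxy-1,4-benzoquinone with α,β-unsaturated aldehydes under amine or diammonium diacetate catalysis. No stereocentre is formed. The step needs C-condensation and one regiochemistry: the substrate has a single ring C–H, and because its tautomers are mirror-symmetric about the axis through the prenyl carbon and the C–H carbon, closure through either neighbouring oxygen leads to the same p-quinone, with the remaining hydroxyl beside the prenyl group and para to the pyran oxygen. The buffered, weakly acidic medium should keep the prenyl group from cyclizing onto that hydroxyl.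

Step 5
Reactants: 9 6-hydroxy-2,2-dimethyl-7-(3-methylbut-2-en-1-yl)-2H-chromene-5,8-dione
Product: 10 6-chloro-2,2-dimethyl-7-(3-methylbut-2-en-1-yl)-2H-chromene-5,8-dione
Conditions: (COCl)2, DMF (cat.), CH2Cl2, 0 °C
Reagents that add atoms: oxalyl chloride, ClC(=O)C(=O)Cl
Why: The hydroxyquinone is a vinylogous carboxylic acid, so the Vilsmeier reagent formed in the flask should convert it into the vinylogous acid chloride by O-activation and chloride addition–elimination.

Step 6
Reactants: 11 2,4,6-trihydroxybenzoic acid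
Product: 12 prop-2-en-1-yl 2,4,6-trihydroxybenzoate
Conditions: allyl bromide, KHCO3, DMF, rt
Reagents that add atoms: allyl bromide, C=CCBr
Why: Hydrogencarbonate deprotonates only the carboxylic acid, so SN2 alkylation of the carboxylate should give the allyl ester and leave the three phenols free.

Step 7
Reactants: 12 prop-2-en-1-yl 2,4,6-trihydroxybenzoate; 2 1-bromo-3-methylbut-2-ene
Product: 13 prop-2-en-1-yl 2,4,6-trihydroxy-3-(3-methylbut-2-en-1-yl)benzoate
Conditions: DBU, THF, 0 °C → rt
Reagents that add atoms: none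
Why: The phenoxide of an acylphloroglucinol is C-nucleophilic at the ring carbons between two oxygens, and because the two free ring positions are equivalent, C-alkylation with one equivalent of the bromide can give only one mono-prenyl isomer.

Step 8
Reactants: 13 prop-2-en-1-yl 2,4,6-trihydroxy-3-(3-methylbut-2-en-1-yl)benzoate
Product: 14 prop-2-en-1-yl 2-hydroxy-4,6-bis(methoxymethoxy)-3-(3-methylbut-2-en-1-yl)benzoate
Conditions: MOMCl (2.1 equiv), i-Pr2NEt, CH2Cl2, 0 °C
Reagents that add atoms: chloromethyl methyl ether, COCCl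
Why: O-Alkylation (acetal formation) should take the non-chelated 4-hydroxyl first and then the less hindered ortho hydroxyl, while the hydroxyl flanked by the prenyl group stays hydrogen-bonded to the ester carbonyl and free.

Step 9
Reactants: 10 6-chloro-2,2-dimethyl-7-(3-methylbut-2-en-1-yl)-2H-chromene-5,8-dione; 14 prop-2-en-1-yl 2-hydroxy-4,6-bis(methoxymethoxy)-3-(3-methylbut-2-en-1-yl)benzoate
Product: 15 prop-2-en-1-yl 2-{[2,2-dimethyl-7-(3-methylbut-2-en-1-yl)-5,8-dioxo-5,8-dihydro-2H-chromen-6-yl]oxy}-4,6-bis(methoxymethoxy)-3-(3-methylbut-2-en-1-yl)benzoate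
Conditions: Cs2CO3, MeCN, 0 °C → rt
Reagents that add atoms: none
Why: Addition–elimination of a phenoxide on a 2-chloro-1,4-quinone (vinylogous acyl substitution) should form the diaryl ether, since the chlorine-bearing carbon is the only quinone carbon with a good leaving group.

Step 10
Reactants: 15 the quinone diaryl ether of step 9
Product: 16 prop-2-en-1-yl 2-{[5,8-dihydroxy-2,2-dimethyl-7-(3-methylbut-2-en-1-yl)-2H-chromen-6-yl]oxy}-4,6-bis(methoxymethoxy)-3-(3-methylbut-2-en-1-yl)benzoate
Conditions: Na2S2O4, EtOAc/H2O, rt, argon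
Reagents that add atoms: none
Why: Dithionite reduction of a quinone to its hydroquinone should leave the alkenes, acetals and ester untouched; the crude product is carried on under argon.

Step 11
Reactants: 16 the hydroquinone allyl ester of step 10
Product: 17 2-{[5,8-dihydroxy-2,2-dimethyl-7-(3-methylbut-2-en-1-yl)-2H-chromen-6-yl]oxy}-4,6-bis(methoxymethoxy)-3-(3-methylbut-2-en-1-yl)benzoic acid
Conditions: Pd(PPh3)4 (5 mol%), morpholine, THF, rt, argon; then pH 4 buffer
Reagents that add atoms: none
Why: In this Tsuji–Trost deallylation zerovalent palladium ionizes the ester at the allyl carbon and morpholine traps the allyl group, so the acid should be released without attack on the hindered carbonyl and without base that would endanger the hydroquinone.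

Step 12
Reactants: 17 the hydroquinone acid of step 11
Product: 18 bis(methoxymethyl) ether of the target (both ring B hydroxyls as OCH2OCH3, ring A hydroxyl free)
Conditions: DCC, DMAP (cat.), CH2Cl2 (high dilution), 0 °C → rt
Reagents that add atoms: none
Why: In this carbodiimide (Steglich-type) lactonization only the hydroquinone hydroxyl ortho to the diaryl ether oxygen can reach the activated carboxyl, so the seven-membered 1,4-dioxepinone ring should close and the other hydroxyl stay free.

Step 13
Reactants: 18 bis(methoxymethyl) ether of the target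
Product: 19 the target depsidone (ring A: free hydroxyl, prenyl group, fused 2,2-dimethyl-2H-pyran; ring B: prenyl group and two hydroxyls; rings joined by an ether oxygen and a lactone)
Conditions: ZnBr2, n-PrSH, CH2Cl2, 0 °C
Reagents that add atoms: none
Why: Lewis acid-assisted cleavage of the aryl methoxymethyl acetals with thiol capture of the methoxymethyl cation should free both phenols quickly, without alcohol or free formaldehyde, so the lactone, the chromene and the prenyl groups should persist.

**Compound list**

1 | 1,2,4,5-tetramethoxybenzene | COc1cc(OC)c(OC)cc1OC | starting material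
2 | 1-bromo-3-methylbut-2-ene | CC(C)=CCBr | starting material
3 | (2,3,5,6-tetramethoxyphenyl)lithium | [Li]c1c(OC)c(OC)cc(OC)c1OC | intermediate
4 | 1,2,4,5-tetramethoxy-3-(3-methylbut-2-en-1-yl)benzene | COc1cc(OC)c(OC)c(CC=C(C)C)c1OC | intermediate
5 | 2,5-dimethoxy-3-(3-methylbut-2-en-1-yl)-1,4-benzoquinone | COC1=CC(=O)C(OC)=C(CC=C(C)C)C1=O | intermediate
6 | 2,5-dihydroxy-3-(3-methylbut-2-en-1-yl)-1,4-benzoquinone | CC(C)=CCC1=C(O)C(=O)C=C(O)C1=O | intermediate
7 | 3-methylbut-2-enal | CC(C)=CC=O | starting material
8 | 2-hydroxy-6-(3-methylbut-2-en-1-ylidene)-3-(3-methylbut-2-en-1-yl)cyclohex-2-ene-1,4,5-trione | CC(C)=CCC1=C(O)C(=O)C(=CC=C(C)C)C(=O)C1=O | intermediate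
9 | 6-hydroxy-2,2-dimethyl-7-(3-methylbut-2-en-1-yl)-2H-chromene-5,8-dione | CC(C)=CCC1=C(O)C(=O)C2=C(OC(C)(C)C=C2)C1=O | intermediate
10 | 6-chloro-2,2-dimethyl-7-(3-methylbut-2-en-1-yl)-2H-chromene-5,8-dione | CC(C)=CCC1=C(Cl)C(=O)C2=C(OC(C)(C)C=C2)C1=O | intermediate
11 | 2,4,6-trihydroxybenzoic acid | OC(=O)c1c(O)cc(O)cc1O | starting material
12 | prop-2-en-1-yl 2,4,6-trihydroxybenzoate | C=CCOC(=O)c1c(O)cc(O)cc1O | intermediate
13 | prop-2-en-1-yl 2,4,6-trihydroxy-3-(3-methylbut-2-en-1-yl)benzoate | C=CCOC(=O)c1c(O)cc(O)c(CC=C(C)C)c1O | intermediate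
14 | prop-2-en-1-yl 2-hydroxy-4,6-bis(methoxymethoxy)-3-(3-methylbut-2-en-1-yl)benzoate | C=CCOC(=O)c1c(O)c(CC=C(C)C)c(OCOC)cc1OCOC | intermediate
15 | prop-2-en-1-yl 2-{[2,2-dimethyl-7-(3-methylbut-2-en-1-yl)-5,8-dioxo-5,8-dihydro-2H-chromen-6-yl]oxy}-4,6-bis(methoxymethoxy)-3-(3-methylbut-2-en-1-yl)benzoate | C=CCOC(=O)c1c(OC2=C(CC=C(C)C)C(=O)C3=C(C=CC(C)(C)O3)C2=O)c(CC=C(C)C)c(OCOC)cc1OCOC | intermediate
16 | prop-2-en-1-yl 2-{[5,8-dihydroxy-2,2-dimethyl-7-(3-methylbut-2-en-1-yl)-2H-chromen-6-yl]oxy}-4,6-bis(methoxymethoxy)-3-(3-methylbut-2-en-1-yl)benzoate | C=CCOC(=O)c1c(Oc2c(CC=C(C)C)c(O)c3OC(C)(C)C=Cc3c2O)c(CC=C(C)C)c(OCOC)cc1OCOC | intermediate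
17 | 2-{[5,8-dihydroxy-2,2-dimethyl-7-(3-methylbut-2-en-1-yl)-2H-chromen-6-yl]oxy}-4,6-bis(methoxymethoxy)-3-(3-methylbut-2-en-1-yl)benzoic acid | OC(=O)c1c(Oc2c(CC=C(C)C)c(O)c3OC(C)(C)C=Cc3c2O)c(CC=C(C)C)c(OCOC)cc1OCOC | intermediate
18 | bis(methoxymethyl) ether of the target depsidone (both ring B hydroxyls protected) | CC(C)=CCc1c(O)c2c(c3c1Oc1c(CC=C(C)C)c(OCOC)cc(OCOC)c1C(=O)O3)C=CC(C)(C)O2 | intermediate
19 | target depsidone CNP0263700.0 | CC(C)=CCc1c(O)c2c(c3c1Oc1c(CC=C(C)C)c(O)cc(O)c1C(=O)O3)C=CC(C)(C)O2 | target

**Step count**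

Total: 13 steps. Longest linear sequence: 10 steps (steps 1–5, then 9–13); the ring B branch is steps 6–8.

**Steps most likely to fail**

Step 4. The condensation may stall because the strongly acidic dihydroxyquinone separates as its diammonium salt, or a second quinone molecule may add to oxatriene 8 before it cyclizes.
- The fallback makes the ring A–C4 bond by organolithium alkylation and closes the pyran by dehydrogenation.
- It sets out from 4: a second ortho-lithiation (n-BuLi, TMEDA) would give [2,3,5,6-tetramethoxy-4-(3-methylbut-2-en-1-yl)phenyl]lithium F1, which with 2 should give 1,2,4,5-tetramethoxy-3,6-bis(3-methylbut-2-en-1-yl)benzene F2.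
- Oxidation with (NH4)2Ce(NO3)6 should give 2,5-dimethoxy-3,6-bis(3-methylbut-2-en-1-yl)-1,4-benzoquinone F3, and NaOH hydrolysis 2,5-dihydroxy-3,6-bis(3-methylbut-2-en-1-yl)-1,4-benzoquinone F4.
- One equivalent of DDQ in benzene should remove hydride from one quinone-bound allylic CH2 and so reach the same oxatriene 8, which closes to 9; this is the cyclodehydrogenation known for prenyl hydroxyquinones such as lapachol. F4 is symmetric, so either prenyl group gives 9, where the fallback comes back to the route.

Step 9. The hindered, chelated phenoxide may react slowly, may attack through its para ring carbon instead of oxygen, or may transfer an electron to the quinone.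
- The fallback delivers the phenoxide intramolecularly through a carboxylate tether.
- It sets out from 14: Pd(PPh3)4 and morpholine should give 2-hydroxy-4,6-bis(methoxymethoxy)-3-(3-methylbut-2-en-1-yl)benzoic acid F5.
- With two equivalents of Cs2CO3 and 10, the exposed carboxylate should add first and give the quinonyl ester 2,2-dimethyl-7-(3-methylbut-2-en-1-yl)-5,8-dioxo-5,8-dihydro-2H-chromen-6-yl 2-hydroxy-4,6-bis(methoxymethoxy)-3-(3-methylbut-2-en-1-yl)benzoate F6.
- The neighbouring phenoxide of F6 should then attack the same quinone carbon through a six-membered transition state and expel the carboxylate, as in the Smiles rearrangement of depsides to diaryl ether acids. This should give 2-{[2,2-dimethyl-7-(3-methylbut-2-en-1-yl)-5,8-dioxo-5,8-dihydro-2H-chromen-6-yl]oxy}-4,6-bis(methoxymethoxy)-3-(3-methylbut-2-en-1-yl)benzoic acid F7.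
- Reduction of F7 with Na2S2O4 comes back to the route at 17.

Step 8. The second alkylation may partly go to the hydroxyl beside the prenyl group, or a third may follow, so that a mixture of regioisomers results.
- The fallback fixes the regiochemistry by protecting before the prenyl group is present and placing it by an aromatic Claisen rearrangement.
- It sets out from 12: MOMCl (2.1 equiv) and i-Pr2NEt should give prop-2-en-1-yl 2-hydroxy-4,6-bis(methoxymethoxy)benzoate F8; the two ortho hydroxyls are equivalent here, so no regiochemical question arises.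
- 3-Chloro-3-methylbut-1-yne, DBU and CuCl2 (cat.) in MeCN should give prop-2-en-1-yl 2,4-bis(methoxymethoxy)-6-[(2-methylbut-3-yn-2-yl)oxy]benzoate F9.
- Semihydrogenation (H2, Pd on CaCO3 poisoned with Pb(OAc)2, quinoline) should give prop-2-en-1-yl 2,4-bis(methoxymethoxy)-6-[(2-methylbut-3-en-2-yl)oxy]benzoate F10.
- Heating F10 in toluene at 110 °C should move the allyl unit by [3,3] shift to the only free ortho carbon, which gives the linear prenyl group of 14, where the fallback comes back to the route.

**Further compounds**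

F1 | step 4 | [2,3,5,6-tetramethoxy-4-(3-methylbut-2-en-1-yl)phenyl]lithium | [Li]c1c(OC)c(OC)c(CC=C(C)C)c(OC)c1OC
F2 | step 4 | 1,2,4,5-tetramethoxy-3,6-bis(3-methylbut-2-en-1-yl)benzene | COc1c(CC=C(C)C)c(OC)c(OC)c(CC=C(C)C)c1OC
F3 | step 4 | 2,5-dimethoxy-3,6-bis(3-methylbut-2-en-1-yl)-1,4-benzoquinone | COC1=C(CC=C(C)C)C(=O)C(OC)=C(CC=C(C)C)C1=O
F4 | step 4 | 2,5-dihydroxy-3,6-bis(3-methylbut-2-en-1-yl)-1,4-benzoquinone | CC(C)=CCC1=C(O)C(=O)C(CC=C(C)C)=C(O)C1=O
F5 | step 9 | 2-hydroxy-4,6-bis(methoxymethoxy)-3-(3-methylbut-2-en-1-yl)benzoic acid | OC(=O)c1c(O)c(CC=C(C)C)c(OCOC)cc1OCOC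
F6 | step 9 | 2,2-dimethyl-7-(3-methylbut-2-en-1-yl)-5,8-dioxo-5,8-dihydro-2H-chromen-6-yl 2-hydroxy-4,6-bis(methoxymethoxy)-3-(3-methylbut-2-en-1-yl)benzoate | O=C(OC1=C(CC=C(C)C)C(=O)C2=C(C=CC(C)(C)O2)C1=O)c1c(O)c(CC=C(C)C)c(OCOC)cc1OCOC
F7 | step 9 | 2-{[2,2-dimethyl-7-(3-methylbut-2-en-1-yl)-5,8-dioxo-5,8-dihydro-2H-chromen-6-yl]oxy}-4,6-bis(methoxymethoxy)-3-(3-methylbut-2-en-1-yl)benzoic acid | OC(=O)c1c(OC2=C(CC=C(C)C)C(=O)C3=C(C=CC(C)(C)O3)C2=O)c(CC=C(C)C)c(OCOC)cc1OCOC
F8 | step 8 | prop-2-en-1-yl 2-hydroxy-4,6-bis(methoxymethoxy)benzoate | C=CCOC(=O)c1c(O)cc(OCOC)cc1OCOC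
F9 | step 8 | prop-2-en-1-yl 2,4-bis(methoxymethoxy)-6-[(2-methylbut-3-yn-2-yl)oxy]benzoate | C=CCOC(=O)c1c(OC(C)(C)C#C)cc(OCOC)cc1OCOC
F10 | step 8 | prop-2-en-1-yl 2,4-bis(methoxymethoxy)-6-[(2-methylbut-3-en-2-yl)oxy]benzoate | C=CCOC(=O)c1c(OC(C)(C)C=C)cc(OCOC)cc1OCOC
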